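Isocryptomerin is cut at O1'–C8a' of the apigenin half. In ring A' the oxygens on C5', C7' and C8a' lie ortho, para and ortho to C4a', which carries the C4' carbonyl, so a 2,4,6-trifluorobenzoyl group can stand in for the phloroglucinol ring. The key step lets the enol oxygen of an aryl/trifluorophenyl 1,3-diketone displace one ortho fluoride, closing pyranone ring C' in one operation and leaving two carbonyl-activated fluorides for later exchange against benzyloxide. The precursor is that diketone, already carrying the finished 6-aryloxy-5,7-dimethoxyflavone with a benzyl-protected ring B; it is assembled from 2,6-dimethoxybenzoquinone in six steps.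

Key step: step 7

Remark: unprimed locants and rings A, C, B denote the 7-methoxyflavone half, primed ones (A', C', B') the apigenin half; 1,3-diketones are drawn as diketo forms although they are largely enolised; the target has no stereocentre.

Step 1
Reactants: 1 2,6-dimethoxy-1,4-benzoquinone
Product: 2 2,6-dimethoxybenzene-1,4-diol
Conditions: Na2S2O4, EtOAc/H2O, rt, N2
Reagents that add atoms: none
Why: Dithionite reduces the p-quinone to the hydroquinone by two-electron, two-proton transfer (quinone reduction), and the air-sensitive product is used at once.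

Step 2
Reactants: 2 2,6-dimethoxybenzene-1,4-diol
Product: 4 1-(3,6-dihydroxy-2,4-dimethoxyphenyl)ethanone, via difluoroboron chelate 3 (not isolated)
Conditions: BF3·OEt2, AcOH, 85 °C; then H2O, 60 °C
Reagents that add atoms: acetic acid, CC(=O)O
Why: Friedel–Crafts C-acetylation (by way of the O-acetate and a Fries shift) takes place at the only kind of free ring carbon, ortho to the unhindered hydroxyl and ortho/para to the two methoxy groups, and the ketone is held as a BF2 chelate with the neighbouring hydroxyl, which blocks a second acylation and is hydrolysed on work-up.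

Step 3
Reactants: 4 1-(3,6-dihydroxy-2,4-dimethoxyphenyl)ethanone; 5 methyl 4-fluorobenzoate
Product: 6 methyl 4-(3-acetyl-4-hydroxy-2,6-dimethoxyphenoxy)benzoate
Conditions: Cs2CO3 (2.5 equiv), degassed DMSO, 110 °C, Ar
Reagents that add atoms: none
Why: SNAr (addition–elimination) at the ester-activated C–F bond of 5; with excess carbonate both hydroxyls are ionised, and the oxygen between the two methoxy groups, whose charge is not delocalised into the acetyl group, is much the stronger nucleophile, so the aryl group should go to the hindered oxygen just as alkyl halides do with 2,5-dihydroxyacetophenones.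

Step 4
Reactants: 6 methyl 4-(3-acetyl-4-hydroxy-2,6-dimethoxyphenoxy)benzoate; 7 4-(benzyloxy)benzoyl chloride
Product: 9 methyl 4-(3-{3-[4-(benzyloxy)phenyl]-3-oxopropanoyl}-4-hydroxy-2,6-dimethoxyphenoxy)benzoate, via dilithium dianion 8 (not isolated)
Conditions: LiN(SiMe3)2 (3.3 equiv), THF, −78 °C; then 7, −78 °C → rt; 1 M HCl
Reagents that add atoms: none
Why: One-flask Baker–Venkataraman-type diketone synthesis in which the acid chloride acylates the enolate carbon of dianion 8 (any O-acylation of the phenoxide is funnelled to the same diketone by base-induced acyl shift), the third equivalent of base stores the product as its enolate, and at −78 °C the acid chloride reacts long before the distal methyl ester can.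

Step 5
Reactants: 9 methyl 4-(3-{3-[4-(benzyloxy)phenyl]-3-oxopropanoyl}-4-hydroxy-2,6-dimethoxyphenoxy)benzoate
Product: 10 methyl 4-({2-[4-(benzyloxy)phenyl]-5,7-dimethoxy-4-oxo-4H-chromen-6-yl}oxy)benzoate
Conditions: TsOH·H2O (10 mol%), toluene, reflux, Dean–Stark
Reagents that add atoms: none
Why: Acid-catalysed cyclodehydration of the o-hydroxyaryl 1,3-diketone (flavone ring closure): the phenol oxygen adds to the protonated carbonyl next to ring B and loss of water gives the aromatic pyranone ring C, under conditions that an aryl benzyl ether and a methyl ester tolerate.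

Step 6
Reactants: 10 methyl 4-({2-[4-(benzyloxy)phenyl]-5,7-dimethoxy-4-oxo-4H-chromen-6-yl}oxy)benzoate; 11 2',4',6'-trifluoroacetophenone
Product: 13 1-[4-({2-[4-(benzyloxy)phenyl]-5,7-dimethoxy-4-oxo-4H-chromen-6-yl}oxy)phenyl]-3-(2,4,6-trifluorophenyl)propane-1,3-dione, via lithium enolate 12 (not isolated)
Conditions: 11 (2.5 equiv), LiN(SiMe3)2 (2.6 equiv), THF, −78 °C; then 10, −78 °C → rt; 1 M HCl, 0 °C
Reagents that add atoms: none
Why: Crossed Claisen condensation in which pre-formed enolate 12 adds to the methyl ester of 10, methoxide leaves and the diketone is deprotonated at once by a second equivalent of enolate, which makes the sequence irreversible, whereas addition of the enolate to the flavone is reversible, 10 has no acidic C–H, and complete enolisation of 11 suppresses its self-condensation.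

Step 7
Reactants: 13 1-[4-({2-[4-(benzyloxy)phenyl]-5,7-dimethoxy-4-oxo-4H-chromen-6-yl}oxy)phenyl]-3-(2,4,6-trifluorophenyl)propane-1,3-dione
Product: 14 2-[4-(benzyloxy)phenyl]-6-[4-(5,7-difluoro-4-oxo-4H-chromen-2-yl)phenoxy]-5,7-dimethoxy-4H-chromen-4-one
Conditions: K2CO3 (2 equiv), DMF, rt → 60 °C
Reagents that add atoms: none
Why: K2CO3 converts the 1,3-diketone into its enolate, whose oxygen on C2' adds to C8a', one of the two fluorine-bearing ortho carbons of the trifluorophenyl ring, to give a Meisenheimer anion whose charge is taken up by the C4' carbonyl through C4a' and is further stabilised inductively by the two remaining fluorines; loss of fluoride restores the arene and forms the O1'–C8a' bond. The closest known reaction type is the base-mediated cyclisation of 1-(2-fluoroaryl)-1,3-diketones to flavones by intramolecular SNAr. Ring C' closes in a six-membered mode at a trigonal carbon, 6-endo-trig when counted across the C8a'=C4a' bond that relays the charge to the carbonyl (an intramolecular oxa-Michael addition followed by elimination), although the delocalised arene also allows a formal 6-exo count across C8a'=C8'. No stereocentre is formed. The selectivity needed is ortho over para fluoride and O- over C-attack: only the ortho carbons are within reach of the tethered oxygen, the two ortho positions are equivalent, attack through C3' would need a four-membered ring, ring B' has no leaving group and the finished unprimed flavone has no acidic proton, so a single product is expected.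

Step 8
Reactants: 14 2-[4-(benzyloxy)phenyl]-6-[4-(5,7-difluoro-4-oxo-4H-chromen-2-yl)phenoxy]-5,7-dimethoxy-4H-chromen-4-one
Product: 16 2-[4-(benzyloxy)phenyl]-6-{4-[5,7-bis(benzyloxy)-4-oxo-4H-chromen-2-yl]phenoxy}-5,7-dimethoxy-4H-chromen-4-one, via 7'-benzyloxy-5'-fluoro intermediate 15 (not isolated)
Conditions: BnOH (2.6 equiv), NaH (2.5 equiv), THF/DMF, 0 °C → 40 °C
Reagents that add atoms: benzyl alcohol, OCc1ccccc1
Why: Twofold intermolecular SNAr with sodium benzyloxide, in which the fluoride at C7' (para to C4a') is expected to leave first and that at C5' (ortho) second, both carbons being activated by the C4' carbonyl, while the aryloxy group on ring B' is a far poorer leaving group than fluoride, so the diaryl ether should stay intact at or below 40 °C.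

Step 9
Reactants: 16 2-[4-(benzyloxy)phenyl]-6-{4-[5,7-bis(benzyloxy)-4-oxo-4H-chromen-2-yl]phenoxy}-5,7-dimethoxy-4H-chromen-4-one
Product: 17 isocryptomerin, 6-[4-(5,7-dihydroxy-4-oxo-4H-chromen-2-yl)phenoxy]-5-hydroxy-2-(4-hydroxyphenyl)-7-methoxy-4H-chromen-4-one
Conditions: BCl3 (10 equiv), C6HMe5 (9 equiv), CH2Cl2, −78 °C → 0 °C; then H2O
Reagents that add atoms: none
Why: Lewis-acid ether cleavage in which BCl3 ionises the three aryl benzyl ethers, the benzyl cations being trapped by pentamethylbenzene (Friedel–Crafts scavenging that keeps them off the electron-rich ring A'), and boron chelated between the C4 carbonyl and the C5 oxygen delivers chloride to the peri methyl group only, so the non-chelated C7 methyl ether and the diaryl ether should survive at or below 0 °C.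

Compound list
1 | 2,6-dimethoxy-1,4-benzoquinone | COC1=CC(=O)C=C(OC)C1=O | starting material
2 | 2,6-dimethoxybenzene-1,4-diol | COc1cc(O)cc(OC)c1O | intermediate
3 | difluoroboron chelate of 4 (boron bridging the ketone oxygen and the ortho phenol oxygen; formed in the flask) | CC1=[O+][B-](F)(F)Oc2cc(OC)c(O)c(OC)c12 | intermediate
4 | 1-(3,6-dihydroxy-2,4-dimethoxyphenyl)ethanone | CC(=O)c1c(O)cc(OC)c(O)c1OC | intermediate
5 | methyl 4-fluorobenzoate | COC(=O)c1ccc(F)cc1 | starting material
6 | methyl 4-(3-acetyl-4-hydroxy-2,6-dimethoxyphenoxy)benzoate | COC(=O)c1ccc(Oc2c(OC)cc(O)c(C(C)=O)c2OC)cc1 | intermediate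
7 | 4-(benzyloxy)benzoyl chloride | O=C(Cl)c1ccc(OCc2ccccc2)cc1 | starting material
8 | dilithium phenoxide/enolate dianion of 6 (formed in the flask) | [Li+].[Li+].COC(=O)c1ccc(Oc2c(OC)cc([O-])c(C([O-])=C)c2OC)cc1 | intermediate
9 | methyl 4-(3-{3-[4-(benzyloxy)phenyl]-3-oxopropanoyl}-4-hydroxy-2,6-dimethoxyphenoxy)benzoate | COC(=O)c1ccc(Oc2c(OC)cc(O)c(C(=O)CC(=O)c3ccc(OCc4ccccc4)cc3)c2OC)cc1 | intermediate
10 | methyl 4-({2-[4-(benzyloxy)phenyl]-5,7-dimethoxy-4-oxo-4H-chromen-6-yl}oxy)benzoate | COC(=O)c1ccc(Oc2c(OC)cc3oc(-c4ccc(OCc5ccccc5)cc4)cc(=O)c3c2OC)cc1 | intermediate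
11 | 2',4',6'-trifluoroacetophenone, 1-(2,4,6-trifluorophenyl)ethanone | CC(=O)c1c(F)cc(F)cc1F | starting material
12 | lithium enolate of 11, lithium 1-(2,4,6-trifluorophenyl)ethenolate (formed in the flask) | [Li+].[O-]C(=C)c1c(F)cc(F)cc1F | intermediate
13 | 1-[4-({2-[4-(benzyloxy)phenyl]-5,7-dimethoxy-4-oxo-4H-chromen-6-yl}oxy)phenyl]-3-(2,4,6-trifluorophenyl)propane-1,3-dione (precursor of the key step) | O=C(CC(=O)c1c(F)cc(F)cc1F)c1ccc(Oc2c(OC)cc3oc(-c4ccc(OCc5ccccc5)cc4)cc(=O)c3c2OC)cc1 | intermediate
14 | 2-[4-(benzyloxy)phenyl]-6-[4-(5,7-difluoro-4-oxo-4H-chromen-2-yl)phenoxy]-5,7-dimethoxy-4H-chromen-4-one (product of the key step) | COc1cc2oc(-c3ccc(OCc4ccccc4)cc3)cc(=O)c2c(OC)c1Oc1ccc(-c2cc(=O)c3c(F)cc(F)cc3o2)cc1 | intermediate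
15 | 2-[4-(benzyloxy)phenyl]-6-{4-[7-(benzyloxy)-5-fluoro-4-oxo-4H-chromen-2-yl]phenoxy}-5,7-dimethoxy-4H-chromen-4-one (formed in the flask) | COc1cc2oc(-c3ccc(OCc4ccccc4)cc3)cc(=O)c2c(OC)c1Oc1ccc(-c2cc(=O)c3c(F)cc(OCc4ccccc4)cc3o2)cc1 | intermediate
16 | 2-[4-(benzyloxy)phenyl]-6-{4-[5,7-bis(benzyloxy)-4-oxo-4H-chromen-2-yl]phenoxy}-5,7-dimethoxy-4H-chromen-4-one | COc1cc2oc(-c3ccc(OCc4ccccc4)cc3)cc(=O)c2c(OC)c1Oc1ccc(-c2cc(=O)c3c(OCc4ccccc4)cc(OCc4ccccc4)cc3o2)cc1 | intermediate
17 | isocryptomerin, 6-[4-(5,7-dihydroxy-4-oxo-4H-chromen-2-yl)phenoxy]-5-hydroxy-2-(4-hydroxyphenyl)-7-methoxy-4H-chromen-4-one | COc1cc2oc(-c3ccc(O)cc3)cc(=O)c2c(O)c1Oc1ccc(-c2cc(=O)c3c(O)cc(O)cc3o2)cc1 | target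

Total step count: 9. Longest linear sequence: 9 steps (1 → 17); compounds 5, 7 and 11 enter as purchased materials.

Steps most likely to fail

Step 6. The electron-rich methyl ester may react too slowly with the enolate, so that on warming the enolate adds to C2 of the pyranone ring or displaces fluoride on a second molecule of ketone. The fallback sets out from 10 and comes back to the route at 13. The ester is saponified with LiOH in THF/H2O at rt to 4-({2-[4-(benzyloxy)phenyl]-5,7-dimethoxy-4-oxo-4H-chromen-6-yl}oxy)benzoic acid F1. With (COCl)2 and catalytic DMF in CH2Cl2 this should give 4-({2-[4-(benzyloxy)phenyl]-5,7-dimethoxy-4-oxo-4H-chromen-6-yl}oxy)benzoyl chloride F2. F2 is added at −78 °C to lithium enolate 12 (2.2 equiv, from 11 and LiN(SiMe3)2 in THF). This C-acylation of a ketone enolate by an acid chloride is complete at a temperature at which the flavone is inert, and acidic work-up should deliver 13.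

Step 3. Addition of the doubly ortho-substituted phenoxide to a fluoroarene activated only by an ester may be slow, and at the temperature then needed, oxidation of the electron-rich dianion or arylation of the chelated oxygen may take over. The fallback sets out from 4 and comes back at 6; it makes no new compound (F0). It is an Ullmann-type C–O coupling of 4 with methyl 4-iodobenzoate: CuI (10 mol%), picolinic acid (20 mol%), K3PO4, DMSO, 90 °C, Ar. Bond formation at copper does not depend on activation of the arene by the ester, and this ligand system is suited to hindered phenols; the chelated hydroxyl, being the poorer ligand and nucleophile, should again stay free.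

Step 8. The exchange may stall after the first fluoride, because the benzyloxy group at C7' makes ring A' less electrophilic. Under the forcing then needed, benzyloxide may add to C2 or C2' with opening of a pyranone ring, or displace the aryloxide from ring B'. The fallback sets out from 15, which is then isolated after treating 14 with one equivalent of NaOCH2Ph at 0 °C, and comes back at 17. The remaining C5' fluoride is exchanged with (E)-benzaldoxime and Cs2CO3 in DMSO at 60–80 °C, a weakly basic hydroxide surrogate. The O-aryl oxime 2-[4-(benzyloxy)phenyl]-6-{4-[7-(benzyloxy)-5-{[(E)-benzylideneamino]oxy}-4-oxo-4H-chromen-2-yl]phenoxy}-5,7-dimethoxy-4H-chromen-4-one F3 (not isolated) should lose benzonitrile by base-induced elimination. This gives 2-[4-(benzyloxy)phenyl]-6-{4-[7-(benzyloxy)-5-hydroxy-4-oxo-4H-chromen-2-yl]phenoxy}-5,7-dimethoxy-4H-chromen-4-one F4. F4 under the conditions of step 9 (BCl3, C6HMe5, CH2Cl2) should give 17.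

Further compounds
F1 | step 6 | 4-({2-[4-(benzyloxy)phenyl]-5,7-dimethoxy-4-oxo-4H-chromen-6-yl}oxy)benzoic acid | OC(=O)c1ccc(Oc2c(OC)cc3oc(-c4ccc(OCc5ccccc5)cc4)cc(=O)c3c2OC)cc1
F2 | step 6 | 4-({2-[4-(benzyloxy)phenyl]-5,7-dimethoxy-4-oxo-4H-chromen-6-yl}oxy)benzoyl chloride | O=C(Cl)c1ccc(Oc2c(OC)cc3oc(-c4ccc(OCc5ccccc5)cc4)cc(=O)c3c2OC)cc1
F0 | step 3 | none | none
F3 | step 8 | 2-[4-(benzyloxy)phenyl]-6-{4-[7-(benzyloxy)-5-{[(E)-benzylideneamino]oxy}-4-oxo-4H-chromen-2-yl]phenoxy}-5,7-dimethoxy-4H-chromen-4-one | COc1cc2oc(-c3ccc(OCc4ccccc4)cc3)cc(=O)c2c(OC)c1Oc1ccc(-c2cc(=O)c3c(O/N=C/c4ccccc4)cc(OCc4ccccc4)cc3o2)cc1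
F4 | step 8 | 2-[4-(benzyloxy)phenyl]-6-{4-[7-(benzyloxy)-5-hydroxy-4-oxo-4H-chromen-2-yl]phenoxy}-5,7-dimethoxy-4H-chromen-4-one | COc1cc2oc(-c3ccc(OCc4ccccc4)cc3)cc(=O)c2c(OC)c1Oc1ccc(-c2cc(=O)c3c(O)cc(OCc4ccccc4)cc3o2)cc1
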